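## The problem

Praesorether F is an achiral, fully aromatic triad in which ring A, a methyl orsellinate unit (A1 CO2Me, A2 CH3, A4 and A6 OH), is tied from A5 through a CH2 bridge to B1 of an orcinol-type ring B (B2 and B6 OH, B4 CH3). B5 of ring B carries an ether oxygen to C1 of ring C, a methyl haematommate unit (C2 CHO, C3 OH, C5 CH3, C6 CO2Me). With no stereocentre in the target, every difficulty is one of position and compatibility. The diaryl ether is the hard bond: B5 lies between B4–CH3 and B6–OH, and C1 between the C2 aldehyde and the C6 ester, so a direct aryl–aryl ether coupling would join two doubly ortho-substituted, electron-rich carbons. The bridge must reach B1 and not the equally activated B3. The groups that will not survive rough treatment are the ring C aldehyde, two methyl esters that must be neither exchanged nor cleaved, four free phenols on electron-rich rings, and the doubly activated diarylmethane CH2. Stereocentres arise only while ring B is alicyclic (B4, B5); they are erased on aromatization and control nothing. The enabling feature is the pattern of ring B, with oxygens at B2 and B6, methyl at B4 and the ether carbon B5 between B4 and B6: it maps onto a 4-aryloxy-5-methylcyclohexane-1,3-dione, in which B5–B6 comes from a malonate, B4–B3–B2–B1 from pent-3-en-2-one, and B1 is the only nucleophilic carbon.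

## Retrosynthesis

**Protecting groups (19 ⇐ 18 ⇐ 17).** No skeletal bond is cut. Target 19 is traced to its ring C methyl ether 18, and 18 to 17, which also carries MOM ethers on A4–O and A6–O and a dioxolane on the C2 aldehyde. The C3–O methyl ether is chosen because it survives acid-catalysed acetalization, alkoxide, hydrogenolysis and Pd/O2, which a MOM ether at that position would not (it is lost to ethylene glycol and acid). In 18 it is the only alkyl ether and sits ortho to the aldehyde, so BCl3 should remove it by chelation. The forward steps ask only for aqueous acid, then BCl3.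

**Oxidation level of ring B (17 ⇐ 16).** Only two hydrogens are removed; no C–C bond is cut. Keeping ring B as a cyclohexane-1,3-dione until the bridge is in place is what fixes the regiochemistry: a resorcinol offers B1 and B3, the dione offers B1 alone. The forward step must dehydrogenate without acid strong enough to strip MOM or dioxolane groups.

**Bridge (16 ⇐ 13 + 14).** The B1–CH2 bond is cut. The bridge carbon is the aldehyde carbon of bis-MOM methyl haematommate 14, joined to dione 13 by reductive Knoevenagel alkylation. The neighbouring cuts are weaker: Friedel–Crafts benzylation of an aromatic ring B has no B1/B3 control, and benzyl halide alkylation of a dione competes with O-alkylation. Aldehyde 14 is one step from methyl haematommate 3, which therefore serves twice. The forward reaction needs the ring C aldehyde masked and the ring A ortho oxygens capped, so that they cannot cyclise onto the dione.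

**Extra carboxyl at B5 (13 ⇐ 11).** The B5–CO2 bond is cut. The activating ester is a benzyl ester so that hydrogenolysis and spontaneous decarboxylation remove it under neutral conditions. A methyl ester would have to be removed beside the ring C methyl ester by halide dealkylation or saponification, and neither distinguishes the two reliably.

**Ring B (11 ⇐ 8 + 9).** The B5–B4 and B1–B6 bonds are cut, opening ring B to aryloxymalonate 8 and (E)-pent-3-en-2-one 9. This is the key disconnection: it removes a ring and both transient stereocentres, and leaves the ether oxygen on an sp3 carbon. The forward Michael–Claisen annulation must beat acylation of the carbanion by the ring C ester.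

**Ether (8 ⇐ 5 + 7; 7 ⇐ 6).** The O–B5 bond is cut as an SN2 displacement of bromide from dibenzyl bromomalonate 7 by phenol 5. This replaces a tetra-ortho-substituted aryl–aryl ether coupling by a Williamson reaction. The aldehyde must already be masked in 5, because an aryloxymalonate with a free ortho aldehyde closes to a benzofuran under base. Bromide 7 comes from dibenzyl malonate 6 by bromination.

**Ring C phenol (5 ⇐ 4 ⇐ 3 ⇐ 1).** The acetal, the C3–O methyl group and the formyl carbon are removed in turn, leading to methyl orsellinate 1. Each forward step relies on the inherent bias of the haematommate nucleus: formylation between the two hydroxyls, then alkylation of the more exposed 4-OH.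

## Roads not taken

**Alternative 1:** Oxygen insertion into a xanthone. The cut is the B6–O and O–acyl pair of a depsidone lactone. Forward, trifluoroperacetic acid would add to the carbonyl of xanthone A2 and ring B carbon B6 would migrate to oxygen, giving depsidone A1. Methanolysis of A1 would then deliver the C6 methyl ester and the B6 phenol in one stroke.
- Merits: all rings stay aromatic, so no dehydrogenation is needed. The migrating ring B is the electron-rich one, so the migration sense is right. The ester and phenol are unveiled together.
- Weak points: a xanthone carbonyl is a doubly vinylogous ester and a poor acceptor for peracids, while the electron-rich ring B is itself open to peracid oxidation. A2 still needs a hindered diaryl ether or benzophenone closure. After A1, a nitrile must become an aldehyde beside esters, and a tosylate and a benzyl ether must be removed. Ring A must then be attached to an aromatic ring B with no B1/B3 control.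
- Comparison: this road is better in never leaving the aromatic oxidation level and in its elegant lactone opening. The chosen plan sets against it a fixed bridge position, no oxidant stronger than O2 with a palladium catalyst, and a ring C whose aldehyde and ester are bought with the starting material.

**Alternative 2:** Ring A from a dioxinone-masked triketide. The cut is the ring A bond between the ester-bearing carbon and the methyl-bearing carbon. Forward, heating diketo-dioxinone A4 in methanol would open the dioxinone with loss of acetone and uptake of methanol, and base followed by acid would then close ring A by aldol condensation and dehydration, giving resorcylate A3.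
- Merits: the aromatization is mild and redox-neutral. The bridge is installed at an sp3 carbon on a symmetric ring B fragment, so there is no B1/B3 question.
- Weak points: A3 still lacks the B5–O–C1 ether. It would have to be added last by oxygenating or halogenating B5 (in competition with the unsubstituted CH of the free resorcinol ring A), followed by the hindered aryl–aryl ether coupling, the hardest bond of the molecule. Ring A is built from scratch although orsellinate is available.
- Comparison: this road is better for the A–B half (no redox adjustment, unambiguous bridge). The chosen plan instead buys ring A and spends its invention on the ether bond, made by SN2 before ring B exists.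

**Alternative 3:** Ring C from a 2-pyranone and an aryloxypropiolate. The cuts are C2–C1 and C5–C6. Forward, heating pyranone A6 with aryloxypropiolate A7 would bring about a Diels–Alder addition across these two bonds followed by loss of CO2, giving the protected target A5.
- Merits: it shares the logic of the chosen plan, since the ether oxygen sits on a non-aromatic carbon when the ring is made. The polarity of both partners matches the needed regiochemistry. CO2 loss makes it irreversible, and the whole skeleton appears in one convergent step.
- Weak points: both bonding termini are congested (the pyranone carbon bearing the dioxolane, the alkyne carbon bearing the tetra-ortho-substituted aryloxy group), and such cycloadditions need high temperature with four MOM ethers and an acetal on board. A7 requires the complete A–B diarylmethane with B5–OH as its only free phenol: an oxidation-prone hydroxyquinol ring whose synthesis brings back both the bridge regiochemistry and the B5 oxygenation problem. The C3 methyl ether must still be cleaved at the end.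
- Comparison: this road is more convergent and needs no dehydrogenation. The chosen plan sets against it fragments reached from methyl orsellinate in at most four mild steps, and a ring B that carries its B5 oxygen from the start.

Key step: step 6

Assumption: methyl orsellinate (1), dibenzyl malonate (6) and (E)-pent-3-en-2-one (9) are taken as commercial; the target is achiral, and chiral intermediates 10–13, 15 and 16 are carried as racemates or diastereomer mixtures.

Abbreviation used in names: ArC = 2-(1,3-dioxolan-2-yl)-3-methoxy-6-(methoxycarbonyl)-5-methylphenyl (ring C, bonded through C1).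

## Route

Step 1
Reactants: 1 methyl orsellinate (methyl 2,4-dihydroxy-6-methylbenzoate)
Product: 3 methyl haematommate (methyl 3-formyl-2,4-dihydroxy-6-methylbenzoate), via aryl chloro(methoxy)methane 2 (not isolated)
Conditions: Cl2CHOMe, TiCl4, CH2Cl2, 0 °C; then 1 M HCl
Reagents that add atoms: dichloromethyl methyl ether, COC(Cl)Cl; water, O
Why: Rieche formylation; the TiCl4-bound phenoxide directs the electrophile ortho, and the position between the two hydroxyls is the most activated, so 3 should be the main isomer with any 5-formyl isomer removed by crystallisation; hydrolysis of chloro ether 2 on work-up releases the aldehyde.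

Step 2
Reactants: 3 methyl haematommate
Product: 4 methyl 3-formyl-2-hydroxy-4-methoxy-6-methylbenzoate
Conditions: MeI (1.1 equiv), K2CO3, acetone, rt
Reagents that add atoms: iodomethane, CI
Why: Williamson etherification; the 4-OH (para to the ester) is the more acidic and exposed phenol, while the 2-OH is locked in a hydrogen bond to the ester carbonyl, so one equivalent of MeI should stop at the 4-O-methyl ether.

Step 3
Reactants: 4 methyl 3-formyl-2-hydroxy-4-methoxy-6-methylbenzoate
Product: 5 methyl 3-(1,3-dioxolan-2-yl)-2-hydroxy-4-methoxy-6-methylbenzoate
Conditions: HOCH2CH2OH, TsOH (cat.), benzene, reflux, Dean–Stark; Et3N quench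
Reagents that add atoms: ethylene glycol, OCCO
Why: Acid-catalysed acetalization driven by azeotropic removal of water; the methyl ether and the hindered, hydrogen-bonded ester are inert, and the aldehyde must be masked now because an aryloxymalonate with a free ortho aldehyde would cyclise to a benzofuran under base.

Step 4
Reactants: 6 dibenzyl malonate
Product: 7 dibenzyl 2-bromomalonate
Conditions: Br2 (1.0 equiv), CH2Cl2, 0 °C to rt
Reagents that add atoms: bromine, BrBr
Why: Electrophilic α-bromination of a malonate through its enol; one equivalent of bromine and the deactivating effect of the first bromine should hold the reaction at the monobromide.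

Step 5
Reactants: 5 methyl 3-(1,3-dioxolan-2-yl)-2-hydroxy-4-methoxy-6-methylbenzoate; 7 dibenzyl 2-bromomalonate
Product: 8 dibenzyl 2-[2-(1,3-dioxolan-2-yl)-3-methoxy-6-(methoxycarbonyl)-5-methylphenoxy]malonate (dibenzyl 2-(ArC-oxy)malonate)
Conditions: K2CO3, acetone, reflux
Reagents that add atoms: none
Why: Williamson-type SN2 displacement at the doubly activated α-bromo diester carbon, the classical preparation of aryloxymalonates; the C1–O–B5 ether is thereby made at an sp3 carbon, and carbonate in acetone is alkoxide-free and too weak to drive acylation of the product carbanion by the ring C ester.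

Step 6
Reactants: 8 dibenzyl 2-(ArC-oxy)malonate; 9 (E)-pent-3-en-2-one
Product: 11 benzyl 1-(ArC-oxy)-6-methyl-2,4-dioxocyclohexane-1-carboxylate (racemic; methyl cis to aryloxy drawn), via Michael adduct 10 (not isolated)
Conditions: KOt-Bu (0.1 equiv), 9 (2 equiv), THF/t-BuOH, −20 °C; then KOt-Bu (1.5 equiv), −20 °C to rt; AcOH quench
Reagents that add atoms: none
Why: Michael–Claisen annulation of the dimedone type with a 2-aryloxymalonate as donor: catalytic KOt-Bu generates the soft tertiary carbanion of 8, which adds 1,4 to 9 and forms the B5–B4 bond (adduct 10); the full equivalent of base then equilibrates the ketone enolates, and only the methyl enolate can reach a benzyl ester through a six-membered transition state, closing ring B by 6-(enolexo)-exo-trig Claisen condensation (B1–B6 bond) with loss of benzyloxide. The closest known reactions are the annulations of 2-alkylmalonates with enones to 4-substituted 4-alkoxycarbonylcyclohexane-1,3-diones. The product rests as its 1,3-dione enolate, which makes the closure irreversible and pulls the reversible conjugate addition forward. The B4 centre is set without control in the addition; the B5 centre arises from the choice between the two diastereotopic ester groups in a chair-like closure that should keep the B4 methyl and the surviving ester equatorial (methyl cis to aryloxy), but neither needs control because both are erased in step 10. The selectivity that matters is chemoselectivity: conjugate addition must outrun acylation of the carbanion by the ring C ester (a five-membered closure), for which the flanking C5 methyl of that ester, the low temperature and the excess of 9 are relied on while the carbanion is free; once B5 is quaternary it can no longer act as a nucleophile. 1,2-Addition is disfavoured for the stabilised carbanion, the enolate at B3 could only close a four-membered ring, and benzyl esters with tert-butoxide avoid ester scrambling, so the B5 ester stays cleavable by hydrogenolysis.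

Step 7
Reactants: 11 benzyl 1-(ArC-oxy)-6-methyl-2,4-dioxocyclohexane-1-carboxylate
Product: 13 methyl 3-(1,3-dioxolan-2-yl)-4-methoxy-6-methyl-2-[(6-methyl-2,4-dioxocyclohexyl)oxy]benzoate (4-(ArC-oxy)-5-methylcyclohexane-1,3-dione; racemic cis/trans mixture), via β-keto acid 12 (not isolated)
Conditions: H2 (1 atm), Pd/C (10 wt %), EtOAc, rt; filter; 45 °C
Reagents that add atoms: none
Why: Hydrogenolysis of the benzyl ester gives β-keto acid 12, which decarboxylates through the usual six-membered transition state on gentle warming; the ring C methyl ester, the methyl ether and the aryl ether are inert, and the doubly ortho-substituted aryl dioxolane is cleaved far more slowly than a benzyl ester. B5 becomes an epimerisable CH, so a cis/trans mixture is expected and is of no consequence.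

Step 8
Reactants: 3 methyl haematommate
Product: 14 methyl 3-formyl-2,4-bis(methoxymethoxy)-6-methylbenzoate
Conditions: MOMCl (3 equiv), NaH (2.5 equiv), DMF, 0 °C to rt
Reagents that add atoms: chloromethyl methyl ether, COCCl
Why: Williamson O-alkylation of both phenoxides (NaH is needed for the chelated 2-OH); capping both ortho oxygens keeps them from cyclising onto the dione after the bridge is formed.

Step 9
Reactants: 13 4-(ArC-oxy)-5-methylcyclohexane-1,3-dione; 14 methyl 3-formyl-2,4-bis(methoxymethoxy)-6-methylbenzoate
Product: 16 methyl 3-{[3-(ArC-oxy)-4-methyl-2,6-dioxocyclohexyl]methyl}-2,4-bis(methoxymethoxy)-6-methylbenzoate (racemic diastereomer mixture; largely enolised), via alkylidene dione 15 (not isolated)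
Conditions: Hantzsch ester (1.1 equiv), L-proline (20 mol %), CH2Cl2, rt
Reagents that add atoms: none
Why: Organocatalytic three-component reductive alkylation (proline-catalysed Knoevenagel condensation, then 1,4-hydride transfer from the Hantzsch ester to alkylidene dione 15); B1 is the only carbon flanked by two carbonyls, so the bridge can form nowhere else, and immediate reduction of 15 forestalls addition of a second dione. The ring C aldehyde stays masked as its dioxolane.

Step 10
Reactants: 16 methyl 3-{[3-(ArC-oxy)-4-methyl-2,6-dioxocyclohexyl]methyl}-2,4-bis(methoxymethoxy)-6-methylbenzoate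
Product: 17 methyl 3-{[3-(ArC-oxy)-2,6-dihydroxy-4-methylphenyl]methyl}-2,4-bis(methoxymethoxy)-6-methylbenzoate
Conditions: Pd(O2CCF3)2 (10 mol %), 4,5-diazafluoren-9-one (10 mol %), O2 (1 atm), DMSO, 80 °C
Reagents that add atoms: none
Why: Aerobic dehydrogenation of a cyclic ketone catalysed by Pd(O2CCF3)2: a divalent palladium enolate at B3 (or B5) undergoes β-hydride elimination from B4, and the resulting cyclohexenedione tautomerises at once to the resorcinol, so a single dehydrogenation suffices while O2 returns the catalyst to divalent palladium. The ligand-buffered medium without added strong acid is chosen to spare the MOM ethers and the dioxolane; both transient stereocentres disappear here.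

Step 11
Reactants: 17 methyl 3-{[3-(ArC-oxy)-2,6-dihydroxy-4-methylphenyl]methyl}-2,4-bis(methoxymethoxy)-6-methylbenzoate
Product: 18 methyl 2-{3-[(2,6-dihydroxy-3-(methoxycarbonyl)-4-methylphenyl)methyl]-2,4-dihydroxy-6-methylphenoxy}-3-formyl-4-methoxy-6-methylbenzoate (praesorether F methylated at C3–O)
Conditions: 2 M HCl, THF/MeOH, 45 °C
Reagents that add atoms: water, O
Why: Acid hydrolysis of acetals: both MOM ethers and the dioxolane are cleaved by dilute aqueous HCl, whereas the aryl methyl ether, both methyl esters and the diaryl ether are stable; dilute conditions keep the released formaldehyde from adding to the resorcinol rings.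

Step 12
Reactants: 18 praesorether F methylated at C3–O
Product: 19 praesorether F (methyl 2-{3-[(2,6-dihydroxy-3-(methoxycarbonyl)-4-methylphenyl)methyl]-2,4-dihydroxy-6-methylphenoxy}-3-formyl-4-hydroxy-6-methylbenzoate)
Conditions: BCl3 (6 equiv), CH2Cl2, −78 to 0 °C; then H2O
Reagents that add atoms: none
Why: Chelation-controlled aryl methyl ether cleavage: BCl3 binds the C2 aldehyde oxygen and the neighbouring C3 methoxy oxygen in a six-membered chelate and chloride removes the methyl group; this demethylation ortho to a carbonyl is standard, 18 holds no other alkyl ether, and methyl esters and the diaryl ether are not attacked at 0 °C.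

## Compound list

1 | methyl orsellinate (methyl 2,4-dihydroxy-6-methylbenzoate) | COC(=O)c1c(C)cc(O)cc1O | starting material
2 | methyl 3-[chloro(methoxy)methyl]-2,4-dihydroxy-6-methylbenzoate (TiCl4-bound, not isolated) | COC(=O)c1c(C)cc(O)c(C(Cl)OC)c1O | intermediate
3 | methyl haematommate (methyl 3-formyl-2,4-dihydroxy-6-methylbenzoate) | COC(=O)c1c(C)cc(O)c(C=O)c1O | intermediate
4 | methyl 3-formyl-2-hydroxy-4-methoxy-6-methylbenzoate | COC(=O)c1c(C)cc(OC)c(C=O)c1O | intermediate
5 | methyl 3-(1,3-dioxolan-2-yl)-2-hydroxy-4-methoxy-6-methylbenzoate | COC(=O)c1c(C)cc(OC)c(C2OCCO2)c1O | intermediate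
6 | dibenzyl malonate | O=C(CC(=O)OCc1ccccc1)OCc1ccccc1 | starting material
7 | dibenzyl 2-bromomalonate | O=C(OCc1ccccc1)C(Br)C(=O)OCc1ccccc1 | intermediate
8 | dibenzyl 2-[2-(1,3-dioxolan-2-yl)-3-methoxy-6-(methoxycarbonyl)-5-methylphenoxy]malonate | COC(=O)c1c(C)cc(OC)c(C2OCCO2)c1OC(C(=O)OCc1ccccc1)C(=O)OCc1ccccc1 | intermediate
9 | (E)-pent-3-en-2-one | C/C=C/C(C)=O | starting material
10 | dibenzyl 2-(ArC-oxy)-2-(4-oxopentan-2-yl)malonate (racemic Michael adduct, not isolated) | O=C(OCc1ccccc1)C(Oc1c(C2OCCO2)c(OC)cc(C)c1C(=O)OC)(C(C)CC(C)=O)C(=O)OCc1ccccc1 | intermediate
11 | benzyl 1-(ArC-oxy)-6-methyl-2,4-dioxocyclohexane-1-carboxylate (racemic; relative configuration drawn, methyl cis to aryloxy) | O=C(OCc1ccccc1)[C@]1(Oc2c(C3OCCO3)c(OC)cc(C)c2C(=O)OC)[C@@H](C)CC(=O)CC1=O | intermediate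
12 | 1-(ArC-oxy)-6-methyl-2,4-dioxocyclohexane-1-carboxylic acid (racemic; relative configuration drawn; not isolated) | OC(=O)[C@]1(Oc2c(C3OCCO3)c(OC)cc(C)c2C(=O)OC)[C@@H](C)CC(=O)CC1=O | intermediate
13 | methyl 3-(1,3-dioxolan-2-yl)-4-methoxy-6-methyl-2-[(6-methyl-2,4-dioxocyclohexyl)oxy]benzoate (racemic cis/trans mixture, B5 epimerisable) | COC(=O)c1c(C)cc(OC)c(C2OCCO2)c1OC1C(C)CC(=O)CC1=O | intermediate
14 | methyl 3-formyl-2,4-bis(methoxymethoxy)-6-methylbenzoate | COC(=O)c1c(C)cc(OCOC)c(C=O)c1OCOC | intermediate
15 | methyl 3-{[3-(ArC-oxy)-4-methyl-2,6-dioxocyclohexylidene]methyl}-2,4-bis(methoxymethoxy)-6-methylbenzoate (alkene geometry and ring stereocentres undefined; not isolated) | COC(=O)c1c(C)cc(OCOC)c(C=C2C(=O)CC(C)C(Oc3c(C4OCCO4)c(OC)cc(C)c3C(=O)OC)C2=O)c1OCOC | intermediate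
16 | methyl 3-{[3-(ArC-oxy)-4-methyl-2,6-dioxocyclohexyl]methyl}-2,4-bis(methoxymethoxy)-6-methylbenzoate (racemic diastereomer mixture) | COC(=O)c1c(C)cc(OCOC)c(CC2C(=O)CC(C)C(Oc3c(C4OCCO4)c(OC)cc(C)c3C(=O)OC)C2=O)c1OCOC | intermediate
17 | methyl 3-{[3-(ArC-oxy)-2,6-dihydroxy-4-methylphenyl]methyl}-2,4-bis(methoxymethoxy)-6-methylbenzoate | COC(=O)c1c(C)cc(OCOC)c(Cc2c(O)cc(C)c(Oc3c(C4OCCO4)c(OC)cc(C)c3C(=O)OC)c2O)c1OCOC | intermediate
18 | methyl 2-{3-[(2,6-dihydroxy-3-(methoxycarbonyl)-4-methylphenyl)methyl]-2,4-dihydroxy-6-methylphenoxy}-3-formyl-4-methoxy-6-methylbenzoate | COC(=O)c1c(C)cc(O)c(Cc2c(O)cc(C)c(Oc3c(C=O)c(OC)cc(C)c3C(=O)OC)c2O)c1O | intermediate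
19 | praesorether F | COC(=O)c1c(C)cc(O)c(Cc2c(O)cc(C)c(Oc3c(C=O)c(O)cc(C)c3C(=O)OC)c2O)c1O | target

## Step count and risk

Total: 12 steps. Longest linear sequence: 10 steps (1, 2, 3, 5, 6, 7, 9, 10, 11, 12) from methyl orsellinate; steps 4 and 8 are side branches.

**Step 6 (key step).** The most likely failure is acylation of the free aryloxymalonate carbanion by the neighbouring ring C ester (five-membered closure followed by loss of one ester), or reversal of the conjugate addition before the Claisen closure, because the new quaternary centre is crowded. Fallback, from 8 and 9 back to 11: the two events are separated. The conjugate addition would be run under solid–liquid phase transfer (K2CO3, Bu4NBr, toluene, 0 °C, large excess of 9), where no alkoxide and only a trace of carbanion are present, and adduct 10 would be isolated. Its kinetic methyl enolate would then be formed with LiN(SiMe3)2 (2.2 equiv, THF, −78 to 0 °C) and would close irreversibly to 11, with no chance of retro-addition. This fallback makes no compound outside the compound list; its entry below is F0.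

**Step 10.** Possible failures are loss of MOM or dioxolane groups under the oxidation conditions, aromatization by expulsion of the ring C phenoxide from B5 instead of loss of hydrogen, or palladation at B1 that leads towards the bridge carbon. Fallback, from 16 back to 17, by Saegusa–Ito oxidation under non-acidic conditions: 16 would be silylated (Me3SiCl, Et3N, then LiN(SiMe3)2, Me3SiCl, THF, −78 °C) to the bis(trimethylsilyl) dienol ether of 16 (F1). Stoichiometric Pd(OAc)2 in MeCN at rt would dehydrogenate F1 across B3–B4, and tautomerisation of the resulting dienone would give the mono(trimethylsilyl) ether of 17 (F2). Brief treatment of F2 with K2CO3 in MeOH would remove the remaining silyl group and return 17.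

**Step 9.** Condensation at the doubly ortho-substituted aldehyde may be slow, giving the acidic dione and the water formed time to unmask the ring C aldehyde, or a second dione may add to 15 before hydride transfer. Fallback, from 14 and 13 back to 16, by direct C-alkylation: 14 would be reduced (NaBH4, MeOH, 0 °C) to methyl 3-(hydroxymethyl)-2,4-bis(methoxymethoxy)-6-methylbenzoate (F3). F3 would be converted (MsCl, Et3N, LiCl, THF) to methyl 3-(chloromethyl)-2,4-bis(methoxymethoxy)-6-methylbenzoate (F4). The potassium enolate of 13 (KOH, water/dioxane, rt, conditions that favour C- over O-benzylation of cyclic 1,3-diones) would be alkylated with F4 to give 16.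

**Step 5.** Displacement by the doubly ortho-substituted phenoxide may be slow, so that bromine transfer to the phenoxide or cyclisation of the product carbanion onto the ring C ester takes over. Fallback, from 6 and 5 back to 8, without base: diazo transfer to 6 (4-acetamidobenzenesulfonyl azide, Et3N, MeCN) would give dibenzyl 2-diazomalonate (F5). Rh2(OAc)4 (1 mol %, benzene, 80 °C) would then insert the carbenoid of F5 into the O–H bond of 5 to give 8.

**Step 3.** The acetalization equilibrium may be unfavourable, or the product may hydrolyse back, because the aldehyde is stabilised by the hydrogen bond to the ortho hydroxyl; slow ester exchange with the glycol is a further risk. Fallback, from 4 and 7 back to 8, with the order inverted: 4 would first be O-alkylated with 7 (K2CO3, acetone, as for salicylaldehyde in the first stage of the classical benzofuran synthesis, where the formyl aryloxymalonate can be isolated) to dibenzyl 2-[2-formyl-3-methoxy-6-(methoxycarbonyl)-5-methylphenoxy]malonate (F6). The aldehyde of F6, now without a hydrogen-bond partner, would be acetalized by silyl transfer (1,2-bis(trimethylsilyloxy)ethane, catalytic Me3SiOTf, CH2Cl2, −78 °C) to give 8.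

## Further compounds

F0 | step 6 | none | none
F1 | step 10 | bis(trimethylsilyl) dienol ether of 16 (2,6-bis(trimethylsilyloxy)cyclohexa-1,5-diene form of ring B) | COC(=O)c1c(C)cc(OCOC)c(CC2=C(O[Si](C)(C)C)C(Oc3c(C4OCCO4)c(OC)cc(C)c3C(=O)OC)C(C)C=C2O[Si](C)(C)C)c1OCOC
F2 | step 10 | mono(trimethylsilyl) ether of 17 (silyl on B6–O) | COC(=O)c1c(C)cc(OCOC)c(Cc2c(O)cc(C)c(Oc3c(C4OCCO4)c(OC)cc(C)c3C(=O)OC)c2O[Si](C)(C)C)c1OCOC
F3 | step 9 | methyl 3-(hydroxymethyl)-2,4-bis(methoxymethoxy)-6-methylbenzoate | COC(=O)c1c(C)cc(OCOC)c(CO)c1OCOC
F4 | step 9 | methyl 3-(chloromethyl)-2,4-bis(methoxymethoxy)-6-methylbenzoate | COC(=O)c1c(C)cc(OCOC)c(CCl)c1OCOC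
F5 | step 5 | dibenzyl 2-diazomalonate | [N-]=[N+]=C(C(=O)OCc1ccccc1)C(=O)OCc1ccccc1
F6 | step 3 | dibenzyl 2-[2-formyl-3-methoxy-6-(methoxycarbonyl)-5-methylphenoxy]malonate | COC(=O)c1c(C)cc(OC)c(C=O)c1OC(C(=O)OCc1ccccc1)C(=O)OCc1ccccc1
A1 | alternative 1 | depsidone with C2 nitrile, C3 tosylate and B2 benzyl ether | Cc1cc(OS(=O)(=O)c2ccc(C)cc2)c(C#N)c2Oc3c(C)cc(OCc4ccccc4)cc3OC(=O)c12
A2 | alternative 1 | xanthone precursor with C2 nitrile, C3 tosylate and B2 benzyl ether | Cc1cc(OS(=O)(=O)c2ccc(C)cc2)c(C#N)c2Oc3c(C)cc(OCc4ccccc4)cc3C(=O)c12
A3 | alternative 2 | methyl 3-[2,6-bis(benzyloxy)-4-methylbenzyl]-2,4-dihydroxy-6-methylbenzoate | COC(=O)c1c(C)cc(O)c(Cc2c(OCc3ccccc3)cc(C)cc2OCc2ccccc2)c1O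
A4 | alternative 2 | 6-{1-[2,6-bis(benzyloxy)-4-methylphenyl]-3,5-dioxohexan-2-yl}-2,2-dimethyl-4H-1,3-dioxin-4-one (racemic) | CC(=O)CC(=O)C(Cc1c(OCc2ccccc2)cc(C)cc1OCc1ccccc1)C1=CC(=O)OC(C)(C)O1
A5 | alternative 3 | protected target (C3 methyl ether, C2 dioxolane, four MOM ethers) | COC(=O)c1c(C)cc(OC)c(C2OCCO2)c1Oc1c(C)cc(OCOC)c(Cc2c(OCOC)cc(C)c(C(=O)OC)c2OCOC)c1OCOC
A6 | alternative 3 | 3-(1,3-dioxolan-2-yl)-4-methoxy-6-methyl-2H-pyran-2-one | COc1cc(C)oc(=O)c1C1OCCO1
A7 | alternative 3 | methyl 3-aryloxypropiolate of the tetra-MOM ring A–ring B phenol | COC(=O)C#COc1c(C)cc(OCOC)c(Cc2c(OCOC)cc(C)c(C(=O)OC)c2OCOC)c1OCOC
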